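**Plan**

- Retrosynthesis: cut O–Si, then C2'–C3' (sp3–sp2) to a chromanylethyl iodide and a C13 (E,E)-alkenyl iodide; return C4 to a ketone; cut C2–C3 of the pyran ring (carbenoid C–H insertion); cut O1–C2 (Mitsunobu) and aryl–C4 (Friedel–Crafts). The alkenyl iodide goes back by carboalumination (C4'–CH3) and propargylation of geranyl bromide (C5'–C6').
- Forward: the benzene ring is bought as 2,5-dimethylhydroquinone; C4/C3 enter as an acetyl group, O1–C2 by etherification, and the pyran ring closes last at C2–C3. The chain is then joined at C2'–C3' and the phenol is freed.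
- Enabling feature: the tertiary C2–H alpha to O1 lies 1,6 to C3 across the rigid arc C4(=O)–C4a=C8a–O1 of the benzene ring, so a carbenoid at C3 reaches it through a six-membered array that becomes the pyranone ring.
- Stereochemistry: C2 comes from (S)-butane-1,3-diol, inverted once in the Mitsunobu step and then retained in the C–H insertion. The 7'E alkene comes from geranyl bromide and the 3'E alkene from syn-carboalumination/iodinolysis, kept in the palladium coupling.

Key step: step 6

Remark on the chemistry: the target is read as (R)-β-tocotrienol, (2R,3'E,7'E). Chroman numbering (O1, C2–C4, C4a, C5–C8, C8a) and chain numbering C1'–C12' are used throughout; trityl means triphenylmethyl.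

**Route**

Step 1
Reactants: 1 2,5-dimethylbenzene-1,4-diol
Product: 2 1-(2,5-dihydroxy-3,6-dimethylphenyl)ethan-1-one
Conditions: AcOH, BF3·OEt2, 110 °C; then H2O
Reagents that add atoms: acetic acid, CC(=O)O
Why: Friedel–Crafts C-acylation of the electron-rich hydroquinone should occur at one of the two symmetry-equivalent free ring positions, and the first acyl group deactivates the ring against a second.

Step 2
Reactants: 2 1-(2,5-dihydroxy-3,6-dimethylphenyl)ethan-1-one
Product: 3 1-{2-hydroxy-3,6-dimethyl-5-[(triisopropylsilyl)oxy]phenyl}ethan-1-one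
Conditions: TIPSCl, imidazole, DMF, rt
Reagents that add atoms: chlorotriisopropylsilane, CC(C)[Si](Cl)(C(C)C)C(C)C
Why: Selective silylation should take the 5-OH only, because the 2-OH is hydrogen-bonded to the ketone and flanked by acetyl and methyl.

Step 3
Reactants: 4 (S)-butane-1,3-diol
Product: 5 (S)-4-(trityloxy)butan-2-ol
Conditions: TrCl, Et3N, DMAP (cat.), CH2Cl2, 0 °C → rt
Reagents that add atoms: trityl chloride, ClC(c1ccccc1)(c1ccccc1)c1ccccc1
Why: Sterically controlled tritylation should take the primary hydroxyl and leave the stereogenic secondary carbinol untouched.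

Step 4
Reactants: 3 1-{2-hydroxy-3,6-dimethyl-5-[(triisopropylsilyl)oxy]phenyl}ethan-1-one; 5 (S)-4-(trityloxy)butan-2-ol
Product: 6 1-{3,6-dimethyl-5-[(triisopropylsilyl)oxy]-2-{[(R)-4-(trityloxy)butan-2-yl]oxy}phenyl}ethan-1-one
Conditions: PPh3, DIAD, toluene, 0 → 40 °C
Reagents that add atoms: none
Why: In this Mitsunobu etherification the acidic ortho-acyl phenol should displace the alkoxyphosphonium group by SN2, which inverts the carbinol carbon from (S) to the (R)-ether needed for C2.

Step 5
Reactants: 6 1-{3,6-dimethyl-5-[(triisopropylsilyl)oxy]-2-{[(R)-4-(trityloxy)butan-2-yl]oxy}phenyl}ethan-1-one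
Product: 9 2-diazo-1-{3,6-dimethyl-5-[(triisopropylsilyl)oxy]-2-{[(R)-4-(trityloxy)butan-2-yl]oxy}phenyl}ethan-1-one, via lithium enolate 7 (not isolated), via trifluoroacetyl diketone 8 (not isolated)
Conditions: LiN(SiMe3)2, THF, −78 °C; CF3CO2CH2CF3; aq NH4Cl; then MsN3, Et3N, H2O, MeCN, rt
Reagents that add atoms: methanesulfonyl azide, CS(=O)(=O)N=[N+]=[N-]; 2,2,2-trifluoroethyl trifluoroacetate, O=C(OCC(F)(F)F)C(F)(F)F (its CF3CO group is held only by 8); lithium hexamethyldisilazide, [Li]N([Si](C)(C)C)[Si](C)(C)C (lithium held only by 7)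
Why: In this detrifluoroacetylative diazo transfer the methyl ketone enolate is C-acylated, and the activated 1,3-diketone should take the diazo group from the sulfonyl azide and lose the trifluoroacetyl group as the N-sulfonyl amide, without touching the ether stereocentre.

Step 6
Reactants: 9 2-diazo-1-{3,6-dimethyl-5-[(triisopropylsilyl)oxy]-2-{[(R)-4-(trityloxy)butan-2-yl]oxy}phenyl}ethan-1-one
Product: 10 (R)-2,5,8-trimethyl-6-[(triisopropylsilyl)oxy]-2-[2-(trityloxy)ethyl]chroman-4-one
Conditions: Rh2(OAc)4 (1 mol %), CH2Cl2, 40 °C, slow addition of 9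
Reagents that add atoms: none
Why: Rh2(OAc)4 expels N2 from 9 to give an electrophilic rhodium carbenoid at C3, which inserts into the tertiary C2–H bond through a three-centre, hydride-transfer-like transition state in which the C3–C2 bond forms as the hydrogen moves to C3. The closest known reaction type is the dirhodium-carboxylate-catalysed intramolecular C–H insertion of ortho-alkoxyaryl diazomethyl ketones alpha to the ether oxygen, which gives chroman-4-ones, together with the established retention of configuration when such carbenoids insert at a stereogenic tertiary C–H. The pyranone ring closes by 1,6-C–H insertion through a six-membered chair-like array (C3, C4, C4a, C8a, O1, C2), the benzene ring holding carbenoid and C–H within reach. The new quaternary stereocentre C2 is controlled by the (R)-ether carbon of 9 alone: carbon takes the place of hydrogen on the same face, so (R)-9 should give (R)-10. The step needs chemoselectivity for C2–H over attack at O1 (oxonium ylide, then [1,2]-shift), over the primary benzylic C–H of the C5 methyl group (indanone) and over the remote ether C–H bonds. This should be secured by the hydridic, tertiary, oxygen-activated character of C2–H, by the low basicity of an aryl ether oxygen that carries no stabilised migrating group (so ylide formation can revert), and by carboxylate ligands on rhodium, which favour insertion over ylide chemistry.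

Step 7
Reactants: 10 (R)-2,5,8-trimethyl-6-[(triisopropylsilyl)oxy]-2-[2-(trityloxy)ethyl]chroman-4-one
Product: 12 2-{(S)-2,5,8-trimethyl-6-[(triisopropylsilyl)oxy]chroman-2-yl}ethan-1-ol, via chroman-4-ol 11 (not isolated)
Conditions: NaBH4, MeOH/THF, 0 °C; then Et3SiH, TFA, CH2Cl2, 0 °C; aq NaHCO3 work-up
Reagents that add atoms: none
Why: Borohydride reduction followed by ionic hydrogenation should replace the C4 oxygen by hydrogen, because the benzylic C4 cation is stabilised by O1 and trapped by the silane, while the same acid/silane pair removes the trityl ether as triphenylmethane and leaves the aryl silyl ether and the quaternary C2 untouched (the descriptor changes to S by priority only).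

Step 8
Reactants: 12 2-{(S)-2,5,8-trimethyl-6-[(triisopropylsilyl)oxy]chroman-2-yl}ethan-1-ol
Product: 13 {[(S)-2-(2-iodoethyl)-2,5,8-trimethylchroman-6-yl]oxy}triisopropylsilane
Conditions: I2, PPh3, imidazole, CH2Cl2, 0 °C → rt
Reagents that add atoms: iodine, II
Why: Appel-type iodination should convert the unhindered primary alcohol into the iodide by SN2 displacement of the oxyphosphonium group.

Step 9
Reactants: 14 geranyl bromide, (E)-1-bromo-3,7-dimethylocta-2,6-diene; 15 1-(trimethylsilyl)propyne
Product: 18 (E)-6,10-dimethylundeca-5,9-dien-1-yne, via lithiated silylpropyne 16 (not isolated), via silylated enyne 17 (not isolated)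
Conditions: 15, n-BuLi, THF, −78 → −20 °C; 14, −78 °C → rt; then K2CO3 (cat.), MeOH, rt
Reagents that add atoms: n-butyllithium, [Li]CCCC (lithium held only by 16)
Why: The silyl-capped propargyl lithium should alkylate the primary allylic bromide by direct SN2 at its propargylic carbon, and methanolysis then removes the alkynyl silane, the (E)-alkene of 14 being carried through unchanged.

Step 10
Reactants: 18 (E)-6,10-dimethylundeca-5,9-dien-1-yne
Product: 20 (1E,5E)-1-iodo-2,6,10-trimethylundeca-1,5,9-triene, via alkenylalane 19 (not isolated)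
Conditions: Me3Al, Cp2ZrCl2 (cat.), CH2Cl2, 0 °C → rt; then I2, THF, −30 → 0 °C
Reagents that add atoms: trimethylaluminium, C[Al](C)C (one methyl stays in 20, the AlMe2 group only in 19); iodine, II
Why: Negishi zirconium-catalysed carboalumination should add methyl and aluminium syn across the terminal alkyne with aluminium at the terminus, and iodinolysis with retention sets the (E)-trisubstituted alkenyl iodide.

Step 11
Reactants: 13 {[(S)-2-(2-iodoethyl)-2,5,8-trimethylchroman-6-yl]oxy}triisopropylsilane; 20 (1E,5E)-1-iodo-2,6,10-trimethylundeca-1,5,9-triene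
Product: 22 triisopropyl{[(R)-2,5,8-trimethyl-2-[(3E,7E)-4,8,12-trimethyltrideca-3,7,11-trien-1-yl]chroman-6-yl]oxy}silane, via alkylzinc iodide 21 (not isolated)
Conditions: 13, Zn dust, LiCl, THF, 40 °C; then 20, PdCl2(dppf) (5 mol %), THF, 45 °C
Reagents that add atoms: zinc, [Zn] (held only by 21)
Why: In this Negishi coupling, zinc insertion into the primary C–I bond and transmetalation to the alkenylpalladium species formed from 20 and zerovalent palladium should join C2' to C3' with retention of the alkene geometry, the wide-bite-angle diphosphine suppressing β-hydride elimination.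

Step 12
Reactants: 22 triisopropyl{[(R)-2,5,8-trimethyl-2-[(3E,7E)-4,8,12-trimethyltrideca-3,7,11-trien-1-yl]chroman-6-yl]oxy}silane
Product: 23 (R)-2,5,8-trimethyl-2-[(3E,7E)-4,8,12-trimethyltrideca-3,7,11-trien-1-yl]chroman-6-ol
Conditions: Bu4NF, AcOH, THF, 0 °C, argon
Reagents that add atoms: none
Why: Fluoride-mediated cleavage of the aryl silyl ether, buffered with acetic acid and run under argon to protect the oxidation-prone chromanol, should free the phenol without touching the triene or C2.

**Compound list**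

1 | 2,5-dimethylbenzene-1,4-diol | Cc1cc(O)c(C)cc1O | starting material
2 | 1-(2,5-dihydroxy-3,6-dimethylphenyl)ethan-1-one | CC(=O)c1c(O)c(C)cc(O)c1C | intermediate
3 | 1-{2-hydroxy-3,6-dimethyl-5-[(triisopropylsilyl)oxy]phenyl}ethan-1-one | CC(=O)c1c(O)c(C)cc(O[Si](C(C)C)(C(C)C)C(C)C)c1C | intermediate
4 | (S)-butane-1,3-diol | C[C@H](O)CCO | starting material
5 | (S)-4-(trityloxy)butan-2-ol | C[C@H](O)CCOC(c1ccccc1)(c1ccccc1)c1ccccc1 | intermediate
6 | 1-{3,6-dimethyl-5-[(triisopropylsilyl)oxy]-2-{[(R)-4-(trityloxy)butan-2-yl]oxy}phenyl}ethan-1-one | CC(=O)c1c(O[C@H](C)CCOC(c2ccccc2)(c2ccccc2)c2ccccc2)c(C)cc(O[Si](C(C)C)(C(C)C)C(C)C)c1C | intermediate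
7 | lithium enolate of 6 (lithium 1-aryl-ethen-1-olate, aryl as in 6) | [Li+].[O-]C(=C)c1c(O[C@H](C)CCOC(c2ccccc2)(c2ccccc2)c2ccccc2)c(C)cc(O[Si](C(C)C)(C(C)C)C(C)C)c1C | intermediate (not isolated)
8 | 4,4,4-trifluoro-1-{3,6-dimethyl-5-[(triisopropylsilyl)oxy]-2-{[(R)-4-(trityloxy)butan-2-yl]oxy}phenyl}butane-1,3-dione | O=C(CC(=O)C(F)(F)F)c1c(O[C@H](C)CCOC(c2ccccc2)(c2ccccc2)c2ccccc2)c(C)cc(O[Si](C(C)C)(C(C)C)C(C)C)c1C | intermediate (not isolated)
9 | 2-diazo-1-{3,6-dimethyl-5-[(triisopropylsilyl)oxy]-2-{[(R)-4-(trityloxy)butan-2-yl]oxy}phenyl}ethan-1-one | [N-]=[N+]=CC(=O)c1c(O[C@H](C)CCOC(c2ccccc2)(c2ccccc2)c2ccccc2)c(C)cc(O[Si](C(C)C)(C(C)C)C(C)C)c1C | intermediate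
10 | (R)-2,5,8-trimethyl-6-[(triisopropylsilyl)oxy]-2-[2-(trityloxy)ethyl]chroman-4-one | C[C@@]1(CCOC(c2ccccc2)(c2ccccc2)c2ccccc2)CC(=O)c2c(C)c(O[Si](C(C)C)(C(C)C)C(C)C)cc(C)c2O1 | intermediate
11 | (2R)-2,5,8-trimethyl-6-[(triisopropylsilyl)oxy]-2-[2-(trityloxy)ethyl]chroman-4-ol, both C4 epimers | C[C@@]1(CCOC(c2ccccc2)(c2ccccc2)c2ccccc2)CC(O)c2c(C)c(O[Si](C(C)C)(C(C)C)C(C)C)cc(C)c2O1 | intermediate (not isolated)
12 | 2-{(S)-2,5,8-trimethyl-6-[(triisopropylsilyl)oxy]chroman-2-yl}ethan-1-ol | C[C@@]1(CCO)CCc2c(C)c(O[Si](C(C)C)(C(C)C)C(C)C)cc(C)c2O1 | intermediate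
13 | {[(S)-2-(2-iodoethyl)-2,5,8-trimethylchroman-6-yl]oxy}triisopropylsilane | C[C@@]1(CCI)CCc2c(C)c(O[Si](C(C)C)(C(C)C)C(C)C)cc(C)c2O1 | intermediate
14 | geranyl bromide, (E)-1-bromo-3,7-dimethylocta-2,6-diene | CC(C)=CCC/C(C)=C/CBr | starting material
15 | 1-(trimethylsilyl)propyne | CC#C[Si](C)(C)C | starting material
16 | 3-lithio-1-(trimethylsilyl)propyne | [Li]CC#C[Si](C)(C)C | intermediate (not isolated)
17 | (E)-(6,10-dimethylundeca-5,9-dien-1-yn-1-yl)trimethylsilane | C[Si](C)(C)C#CCC/C=C(\C)CCC=C(C)C | intermediate (not isolated)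
18 | (E)-6,10-dimethylundeca-5,9-dien-1-yne | C#CCC/C=C(\C)CCC=C(C)C | intermediate
19 | dimethyl[(1E,5E)-2,6,10-trimethylundeca-1,5,9-trien-1-yl]alane | C[Al](C)/C=C(\C)CC/C=C(\C)CCC=C(C)C | intermediate (not isolated)
20 | (1E,5E)-1-iodo-2,6,10-trimethylundeca-1,5,9-triene | I/C=C(\C)CC/C=C(\C)CCC=C(C)C | intermediate
21 | {2-[(S)-2,5,8-trimethyl-6-[(triisopropylsilyl)oxy]chroman-2-yl]ethyl}zinc iodide | C[C@@]1(CC[Zn]I)CCc2c(C)c(O[Si](C(C)C)(C(C)C)C(C)C)cc(C)c2O1 | intermediate (not isolated)
22 | triisopropyl{[(R)-2,5,8-trimethyl-2-[(3E,7E)-4,8,12-trimethyltrideca-3,7,11-trien-1-yl]chroman-6-yl]oxy}silane | CC(C)=CCC/C(C)=C/CC/C(C)=C/CC[C@]1(C)CCc2c(C)c(O[Si](C(C)C)(C(C)C)C(C)C)cc(C)c2O1 | intermediate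
23 | (R)-2,5,8-trimethyl-2-[(3E,7E)-4,8,12-trimethyltrideca-3,7,11-trien-1-yl]chroman-6-ol, (R)-β-tocotrienol | CC(C)=CCC/C(C)=C/CC/C(C)=C/CC[C@]1(C)CCc2c(C)c(O)cc(C)c2O1 | target

**Count and risks**

Total step count: 12. Longest linear sequence: 9 steps (steps 1, 2, 4, 5, 6, 7, 8, 11, 12).

Steps most likely to fail:

1. Step 6. The carbenoid may be diverted into oxonium-ylide formation at O1 followed by a [1,2]-shift, into insertion at the benzylic C–H of the C5 methyl group, or into carbene dimerisation if insertion at the hindered tertiary C–H is slow. The fallback closes the pyran ring at O1–C2 instead; it sets out from 1 and comes back at 12.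
   - 1 is condensed with methyl vinyl ketone and HC(OMe)3 in MeOH (cat. H2SO4) to the racemic cyclic ketal 2-methoxy-2,5,8-trimethylchroman-6-ol F1.
   - Silylation (TIPSCl, imidazole, DMF) gives its silyl ether [(2-methoxy-2,5,8-trimethylchroman-6-yl)oxy]triisopropylsilane F2.
   - Dilute HCl in acetone–water opens the ketal to the keto phenol 4-{2-hydroxy-3,6-dimethyl-5-[(triisopropylsilyl)oxy]phenyl}butan-2-one F3.
   - Wittig methylenation with excess Ph3P=CH2 (from Ph3PCH3Br and KOt-Bu, THF) gives the alkenyl phenol 3,6-dimethyl-2-(3-methylbut-3-en-1-yl)-4-[(triisopropylsilyl)oxy]phenol F4.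
   - An enantioselective domino Wacker cyclisation/methoxycarbonylation (Pd(OCOCF3)2, the enantiomer of the Bn-BOXAX ligand that delivers the (S)-product, p-benzoquinone, CO, MeOH, rt) should give methyl 2-{(S)-2,5,8-trimethyl-6-[(triisopropylsilyl)oxy]chroman-2-yl}acetate F5.
   - LiAlH4 in THF at 0 °C reduces F5 to 12.

2. Step 4. SN2 attack of the doubly ortho-substituted, hydrogen-bonded phenol on the secondary alkoxyphosphonium ion may be slow, so that elimination of the alcohol or alkylation of the hydrazide takes over. The fallback separates activation from displacement; it sets out from 5 and comes back at 6. 5 is converted with MsCl and Et3N (CH2Cl2, 0 °C) into (S)-4-(trityloxy)butan-2-yl methanesulfonate F6. F6 then alkylates the caesium phenoxide of 3 (Cs2CO3, DMF, 60 °C) with inversion to give 6.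

3. Step 7. The C4 cation may be lost to elimination to the 2H-chromene followed by acid-catalysed dimerisation, or the aryl silyl ether may be partly lost in the acid. The fallback replaces the cationic hydride transfer by elimination and catalytic hydrogenation; it sets out from 10 and comes back at 12.
   - 10 is reduced with NaBH4 (MeOH/THF, 0 °C) and the chroman-4-ol 11 is isolated.
   - MsCl, Et3N and DMAP (CH2Cl2, 0 °C) give (2R)-2,5,8-trimethyl-6-[(triisopropylsilyl)oxy]-2-[2-(trityloxy)ethyl]chroman-4-yl methanesulfonate F7, which should eliminate in the flask to (R)-triisopropyl{[2,5,8-trimethyl-2-[2-(trityloxy)ethyl]-2H-chromen-6-yl]oxy}silane F8. F8 is kept cold and in the dark to avoid electrocyclic ring opening.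
   - Hydrogenation over Pd(OH)2/C (H2, EtOAc/EtOH, rt) should saturate C3=C4 and hydrogenolyse the trityl ether to give 12.

**Further compounds**

F1 | step 6 | 2-methoxy-2,5,8-trimethylchroman-6-ol (racemic) | COC1(C)CCc2c(C)c(O)cc(C)c2O1
F2 | step 6 | [(2-methoxy-2,5,8-trimethylchroman-6-yl)oxy]triisopropylsilane (racemic) | COC1(C)CCc2c(C)c(O[Si](C(C)C)(C(C)C)C(C)C)cc(C)c2O1
F3 | step 6 | 4-{2-hydroxy-3,6-dimethyl-5-[(triisopropylsilyl)oxy]phenyl}butan-2-one | CC(=O)CCc1c(C)c(O[Si](C(C)C)(C(C)C)C(C)C)cc(C)c1O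
F4 | step 6 | 3,6-dimethyl-2-(3-methylbut-3-en-1-yl)-4-[(triisopropylsilyl)oxy]phenol | C=C(C)CCc1c(C)c(O[Si](C(C)C)(C(C)C)C(C)C)cc(C)c1O
F5 | step 6 | methyl 2-{(S)-2,5,8-trimethyl-6-[(triisopropylsilyl)oxy]chroman-2-yl}acetate | C[C@@]1(CC(=O)OC)CCc2c(C)c(O[Si](C(C)C)(C(C)C)C(C)C)cc(C)c2O1
F6 | step 4 | (S)-4-(trityloxy)butan-2-yl methanesulfonate | C[C@H](OS(C)(=O)=O)CCOC(c1ccccc1)(c1ccccc1)c1ccccc1
F7 | step 7 | (2R)-2,5,8-trimethyl-6-[(triisopropylsilyl)oxy]-2-[2-(trityloxy)ethyl]chroman-4-yl methanesulfonate, both C4 epimers | C[C@@]1(CCOC(c2ccccc2)(c2ccccc2)c2ccccc2)CC(OS(C)(=O)=O)c2c(C)c(O[Si](C(C)C)(C(C)C)C(C)C)cc(C)c2O1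
F8 | step 7 | (R)-triisopropyl{[2,5,8-trimethyl-2-[2-(trityloxy)ethyl]-2H-chromen-6-yl]oxy}silane | C[C@@]1(CCOC(c2ccccc2)(c2ccccc2)c2ccccc2)C=Cc2c(C)c(O[Si](C(C)C)(C(C)C)C(C)C)cc(C)c2O1
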